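Late in each earlier run the target reading has stopped moving, so we count what stands there in turnovers. The turnover count (a turnover number) is target made per enzyme charged.

all flasks: enzyme 0.01 mol%

| flask | starting material | second substrate | protic impurity | remark | time |
|---|---|---|---|---|---|
| grey | 0.050 M | 1.2 equiv | 0.015 M | run made earlier |  |
| amber | 0.025 M | 1.2 equiv | 0.015 M | run made earlier |  |
| green | 0.10 M | 1.2 equiv | 0.015 M | run made earlier |  |
| noon | 0.050 M | 1.20 equiv (fed, over 1.5 min) | 0.0150 M | all else is in the flask from the start; the feed brings no volume worth counting | 2.0 min |
| dusk | 0.050 M (fed, over 1.5 min) | 1.20 equiv | 0.0150 M | all else is in the flask from the start; the feed brings no volume worth counting | 2.0 min |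
| summer | 0.050 M | 1.20 equiv (in portions, 5, over 1.5 min) | 0.0150 M | first portion at the start, last at 1.5 min | 2.0 min |
| spring | 0.050 M | 1.20 equiv | 0.0150 M | everything together at the start | 2.0 min |

| run | time / s | target / % |
|---|---|---|
| grey | 10.0 | 17 |
| grey | 20.0 | 26 |
| grey | 40.0 | 28 |
| grey | 80.0 | 27 |
| amber | 10.0 | 12 |
| amber | 20.0 | 13 |
| amber | 40.0 | 18 |
| amber | 80.0 | 14 |
| green | 10.0 | 30 |
| green | 20.0 | 32 |
| green | 40.0 | 34 |
| green | 80.0 | 33 |

(readings scatter by 2 percentage points)



- which flask leads in amount of target, in percent of the starting material charged ("all alike" within 1.5 percentage points) (noon / dusk / summer / spring / all alike)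
- how much target is there at the end, in percent of the starting material charged: noon
- how much target is there at the end, in percent of the starting material charged: dusk
- how much target is there at the end, in percent of the starting material charged: summer
- how much target is there at the end, in percent of the starting material charged: spring

Take grey in slow motion. In its first 10.0 s the count reaches 1700, and this is the fast stretch. At 20.0 s target reads 26%, and the further step to 28% at 40.0 s lies within the scatter. Then the run is flat. The mean of the readings from 20.0 s on gives 2700 turnovers for grey, and the same mean gives 1500 for amber and 3300 for green.

From amber to grey the product of the two substrate charges grows by a factor 4.00, while the count grows by 1.80. We carry the turnover exponent, the power of that product with which the count grows, here 0.424. From grey to green the count gains a factor of just 1.22, so we use the exponent between grey and amber.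

Spring repeats grey's recipe, so we expect grey's level. For summer we try a rough scaling: we take the product at its first portion, as a trial figure and with no claim that the later portions stay idle. That divides the product by 5 and gives 1360 turnovers, or 13.6%.

The forecast has spring leading, with spring at 27% (25% to 29%), summer at 11.5% (7% to 17%), and noon and dusk at 5% each (2% to 11%). Its ground is that “something is dying rather than running out”. Our summer figure lies above its 11.5%, within its range.

Spring leads with 26.6%, then come dusk at 21.5%, noon at 14.5% and summer at 12.9%.

    starting material + enzyme ⇌ starting complex (K = 43.0 L mol⁻¹, k = 5.29 × 10⁵ L mol⁻¹ s⁻¹)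
    second substrate + starting complex ⇌ ternary complex (K = 13.0 L mol⁻¹, k = 6.76 × 10⁵ L mol⁻¹ s⁻¹)
    ternary complex → enzyme + target (k = 1440 s⁻¹)
    starting material + protic impurity → quenched substrate (k = 0.995 L mol⁻¹ s⁻¹)
    enzyme ⇌ dormant form (K = 2.20, k = 0.0553 s⁻¹)
    starting material + target → side product (k = 3.61 L mol⁻¹ s⁻¹)

In spring, while enzyme passed into dormant form (68.7% of the catalyst, 31.3% free), starting material, the limiting reagent, went to target, quenched substrate (12.2%) and, meeting target, side product (61.2%, each percentage counting two), until 0% stood. Summer's count came to 1290 against our 1360, but that closeness is no check: in summer the step of second substrate onto starting complex had 37% of its turnover behind it by 0.400 min and half by 0.517 min, later than the second portion at 0.375 min. In the neighbour of summer with 2.00 equiv of second substrate, the same trial scaling puts the first-portion product at 0.333 of grey's, and the exponent gives 1690 turnovers, or 16.9%. The computed flask holds 17.0%.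

The runs were computed from invented constants, noise included.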